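common to all: free catalyst 2.5 mM
- grey: solid substrate 0.028 M; reagent 0.15 M; temperature 85 °C; run made earlier
- violet: solid substrate 0.051 M; reagent 0.15 M; temperature 96 °C; run made earlier
- red: solid substrate 0.086 M; reagent 0.15 M; temperature 85 °C; run made earlier
- midnight: solid substrate 0.10 M; reagent 0.150 M; temperature 100 °C; time 10 d
- noon: solid substrate 0.030 M; reagent 0.150 M; temperature 80 °C; time 10 d

| run | time / d | product / % | solid substrate / % |
|---|---|---|---|
| grey | 4.00 | 64.6 | 0.3 |
| grey | 8.00 | 87.6 | 0.1 |
| grey | 10.0 | 92.4 | 0.8 |
| grey | 15.0 | 97.0 | 0.5 |
| violet | 0.833 | 10.0 | 56.0 |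
| violet | 2.50 | 50.9 | 0 |
| violet | 5.00 | 83.5 | 0.4 |
| violet | 8.00 | 94.8 | 0 |
| red | 4.00 | 33.6 | 25.7 |
| red | 8.00 | 68.8 | 0 |
| red | 10.0 | 78.8 | 0.3 |
| red | 15.0 | 90.7 | 0 |

(standard deviation of a reading: 0.3 percentage points)

- solid, in amounts per volume of the solution: solid substrate
- the analysis behind the earlier runs scatters by 0.3 percentage points, standard deviation
- steps under discussion: starting material + free catalyst -> catalyst intermediate A; reagent + catalyst intermediate A <-> catalyst intermediate B; catalyst intermediate B <-> free catalyst + product; solid substrate <-> starting material; catalyst intermediate B -> spent catalyst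
- at the start none of the solid substrate is in solution
- what has only dissolved of solid substrate counts as not reacted

- the winner by amount of product, in percent of the solid substrate charged; "neither" if no more than 2 percentage points parts them (midnight / noon / neither)
- how much product is there at the end, in percent of the solid substrate charged: midnight
- how much product is there at the end, in percent of the solid substrate charged: noon

1. In the vessel, watch c, the concentration of dissolved starting material: with free catalyst at 2.5 mM in every run, the readings suggest that product forms in proportion to c.

2. Once the solid is gone, the unreacted part decays exponentially (pseudo-first-order). Grey gives 0.262 d⁻¹ for the tail constant k, the fraction of unreacted material converted per day. Violet reads 0.436 d⁻¹. Red, with its heavier charge, reads 0.193 d⁻¹, less than grey.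

3. At the start c is zero, and it climbs while the solid dissolves, so the curve starts flat and bends upward: violet at 0.833 d held 17.3 mM dissolved, with 56.0 % of its charge still solid. At 4.00 d, red held S = 35.0 mM in solution. Its mean slope, 7.22 mM d⁻¹, stands against k·S = 6.75 mM d⁻¹.

4. Noon's charge of 0.030 M lies below S, so its solid should all pass into solution. Taking ln k as linear in temperature gives 0.208 d⁻¹. Product should cross the unreacted part at 3.33 d and reach 87.5 % at 10 d, still rising.

5. Midnight's charge of 0.10 M exceeds S, so part of it should stay solid for a while. Scaled for temperature and for red's loss, k = 0.387 d⁻¹. A plain exponential at that k over 10 d gives midnight 97.9 %. That counts the whole charge as dissolved from the first moment, so it stands as an upper estimate.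

6. The forecast, holding that “product formation looks first order in dissolved starting material”, names midnight: 95 % (88 % to 98.5 %) for midnight and 83 % (77 % to 88 %) for noon. The reckoning above also puts midnight first, but it stands higher than the forecast for midnight and for noon.

The flasks give midnight as the winner, with 92.6 % for midnight and 85.9 % for noon.

    starting material + free catalyst → catalyst intermediate A (k = 0.230 M⁻¹ min⁻¹, Ea = 64.0 kJ mol⁻¹)
    reagent + catalyst intermediate A ⇌ catalyst intermediate B (K = 5.80 M⁻¹, k = 1.10 M⁻¹ min⁻¹, Ea = 79.0 kJ mol⁻¹, ΔH = −18.0 kJ mol⁻¹)
    catalyst intermediate B ⇌ free catalyst + product (K = 0.250 M, k = 0.690 min⁻¹, Ea = 112 kJ mol⁻¹, ΔH = −2.00 kJ mol⁻¹)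
    solid substrate ⇌ starting material, rate k4*(cs4 - [starting material]) while solid is left; crystals form when [starting material] > cs4 (solubility = 48.0 mM, k = 5.00 × 10⁻⁴ min⁻¹)
    catalyst intermediate B → spent catalyst (k = 1.40 × 10⁻⁵ min⁻¹, Ea = 129 kJ mol⁻¹)
    (constants at 100 °C)

In noon, free catalyst has a half-life of 0.48 d by the entry step at 0.516 d, far longer than the forward half-lives at 10.0 d of catalyst intermediate A (0.36 h) and catalyst intermediate B (0.13 h). Free catalyst is the resting state there, at 82.3 % of the catalyst charged. Noon's starting material decays between 4.0 d and 10 d at 0.215 d⁻¹, against 0.208 d⁻¹ carried from grey's 0.262 d⁻¹, and its crossing comes at 3.65 d. In midnight, solid substrate still stands at 6.50 % at 5.00 d.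

(Readings and results were computed with made-up constants; noise was put on by code.)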